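The readings come from a simulation for an exercise, noise included.

The J left over after 5.00 h is what I read first: teal keeps 47.2 % and ochre 16.6 %, although ochre got 4.08 times the E of teal.

all flasks: J 0.10 M
- teal: L 1 mM; E 0.71 mM; run made earlier
- ochre: L 1 mM; E 2.9 mM; run made earlier
- alpha: L 1.00 mM; E 0.50 mM; time 10 h
- beta: L 1.00 mM; E 2.0 mM; time 10 h

- teal (time / h: G / %, J / %): 0.333: 3.8, 95.9; 1.00: 13.7, 85.9; 2.00: 26.0, 73.7; 2.50: 30.9, 67.0; 4.00: 45.8, 53.4; 5.00: 52.7, 47.2
- ochre (time / h: G / %, J / %): 0.417: 12.2, 87.1; 0.667: 20.1, 78.8; 1.00: 30.7, 69.7; 2.00: 52.1, 47.6; 3.00: 67.9, 32.2; 5.00: 83.6, 16.6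

(readings scatter by 0.5 percentage points)

- the average divides the monomer in chains by the number of chains begun, living and dead together
- what may be going on: J + E -> D + G; D + L -> Q; J + D -> G + D; 2 E -> Z
- the earlier runs do not show the number of chains; that part of a forecast is a guess

- which of the two ends with the longer chains by the average number of monomer units in a chain (chains begun, living or dead) ("neither" if they lie within 10 %) (alpha / beta / neither)
- average number of monomer units in a chain (chains begun, living or dead) at the end, alpha
- average number of monomer units in a chain (chains begun, living or dead) at the end, beta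

G and J add up to about the charge in both runs, so Q and Z hold no monomer. I take J to fall in proportion to [D], with few chains dying, so the slope ln(charged/left)/time counts chains: 0.150 h⁻¹ for teal and 0.359 h⁻¹ for ochre, a ratio of 2.39. That ratio, read from the last readings, stays below the charge ratio, which I read as an initiator efficiency that falls as the charge rises, since the step to Z takes two E at a turn. My own law for the chain count N at an E charge c is N = c/(1 + c/x). The two slopes give x = 2.38 mM: the crossover charge, the charge of E at which half of it begins chains and the rest goes to Z. The absolute scale of N is a guess, since the runs show no chain count.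

Beta looks nearly like ochre, yet ochre's N is 1.31 mM and beta's 1.09 mM. Beta's slope is therefore lower, at 0.299 h⁻¹, which gives 94.9 % conversion and a length of 87.3. By the same reckoning ochre at its last reading stands at 63.9, so I expect beta to end longer, with fewer chains and twice the time. Alpha, scaled from teal's 0.547 mM to 0.413 mM, has slope 0.113 h⁻¹, conversion 67.8 % and length 164.

The forecast, holding that dimerisation “competes with initiation”, names alpha, with 175 for alpha and 94 for beta. My lengths are lower, but I name the same flask.

Alpha ends at 168 and beta at 95.1, so the longer chains are in alpha.

    J + E → D + G (k = 51.0 M⁻¹ h⁻¹)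
    D + L → Q (k = 55.0 M⁻¹ h⁻¹)
    J + D → G + D, rate k3*[D]*[J] (k = 350 M⁻¹ h⁻¹)
    2 E → Z (k = 3300 M⁻¹ h⁻¹)

In beta at 10.0 h, D and Q together come to 0.981 mM, half of the E charged, where the crossover charge gave an efficiency of 54.4 %. For the neighbouring flask, like beta but with 3.40 mM of E, the crossover charge gives N = 1.40 mM. Scaling beta's length by the chains and by G, 97.3 % against 93.4 %, gives 77.1, and that flask ends at 75.4.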